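**Retrosynthetic overview** (cembrane numbering: C1/C2 lactone carbons, C7 OAc, C8/C11 peroxide carbons)
1. The last step closes the 14-membered ring at C1–C14: the allyl radical from a Z-allylic bromide adds to C1 of a 3-(phenylsulfonylmethyl)butenolide and ejects PhSO2•. This sets C1 anti to C2 and unveils the exocyclic methylene in the same event.
2. The butenolide comes from ring-closing metathesis of the 2-(sulfonylmethyl)acrylate of the C2 vinyl carbinol, itself from a ligand-controlled divinylzinc addition to an enal.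
3. The 1,2-dioxane comes from SN2 closure of a C8 tertiary hydroperoxide onto a C11 allylic chloride. The C8–OOH/C7–OH pair comes from H2O2 opening of a Shi epoxide; C11 and the 12Z olefin come from a Z-alkenylzinc addition to an aldehyde.
4. The C2–C11 chain comes from organocopper addition to methyl but-2-ynoate (3E), isopropenyl Grignard addition and a Claisen rearrangement (7E, later the epoxide).
5. Ring order: 1,2-dioxane, then butenolide, then the 14-membered carbocycle.

Assumption: the target is the structure drawn by the SMILES, i.e. (1S,2R,7S,8R,11S), 3E, 12Z; the two ligand antipodes in steps 6 and 14 are assigned from the usual amino-alcohol/zinc facial model and would be swapped if the sense proves opposite.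

**Step 1**
Reactants: 1 2-(2-bromoethyl)-1,3-dioxolane; 2 methyl but-2-ynoate
Product: 5 methyl (2E)-3-methyl-6-oxohex-2-enoate, via Grignard reagent 3 (not isolated), via dioxolane ester 4 (not isolated)
Conditions: Mg, THF, 25 °C; CuBr·SMe2 (1.0 equiv), −78 °C, then 2, −78 °C, MeOH quench; then 2 M HCl, THF, 20 °C
Reagents that add atoms: water, O
Why: Syn carbocupration (conjugate addition) of the organocopper reagent to the ynoate puts the new chain trans to the ester, which fixes the 3E olefin, and the dioxolane is hydrolysed in the same pot.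

**Step 2**
Reactants: 5 methyl (2E)-3-methyl-6-oxohex-2-enoate; 6 isopropenylmagnesium bromide
Product: 7 methyl (2E)-6-hydroxy-3,7-dimethylocta-2,7-dienoate (racemic at C6)
Conditions: THF, −78 °C; aq. NH4Cl
Reagents that add atoms: none
Why: Grignard 1,2-addition at −78 °C is selective for the aldehyde over the β,β-disubstituted enoate; the new carbinol center is erased in step 3.

**Step 3**
Reactants: 7 methyl (2E)-6-hydroxy-3,7-dimethylocta-2,7-dienoate; 8 ethyl vinyl ether
Product: 10 methyl (2E,6E)-3,7-dimethyl-10-oxodeca-2,6-dienoate, via allyl vinyl ether 9 (not isolated)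
Conditions: Hg(OAc)2 (10 mol%), 8 (solvent), reflux; concentrate; PhMe, 120 °C, sealed tube
Reagents that add atoms: none
Why: Mercury-catalysed vinyl transfer then Claisen rearrangement through a chair with the chain equatorial gives the E trisubstituted olefin (about 9:1, minor isomer removed by chromatography) and the aldehyde directly, with the enoate untouched.

**Step 4**
Reactants: 11 but-2-yn-1-ol
Product: 13 (2Z)-3-iodobut-2-en-1-ol, via alkenylaluminate 12 (not isolated)
Conditions: NaAlH2(OCH2CH2OMe)2, THF, 0 °C; then I2, −78 → 0 °C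
Reagents that add atoms: iodine, II
Why: Alkoxide-directed trans-hydroalumination of the propargylic alcohol places Al on the distal carbon and iodinolysis with retention gives only the Z vinyl iodide, the source of the 12Z olefin.

**Step 5**
Reactants: 13 (2Z)-3-iodobut-2-en-1-ol
Product: 14 tert-butyl{[(2Z)-3-iodobut-2-en-1-yl]oxy}dimethylsilane
Conditions: TBSCl, imidazole, DMF, 0 → 20 °C
Reagents that add atoms: tert-butyldimethylsilyl chloride, CC(C)(C)[Si](C)(C)Cl
Why: Standard silylation of the primary allylic alcohol masks it until step 18.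

**Step 6**
Reactants: 10 methyl (2E,6E)-3,7-dimethyl-10-oxodeca-2,6-dienoate; 14 tert-butyl{[(2Z)-3-iodobut-2-en-1-yl]oxy}dimethylsilane (2.2 equiv)
Product: 17 methyl (2E,6E,10S,11Z)-13-[(tert-butyldimethylsilyl)oxy]-10-hydroxy-3,7,11-trimethyltrideca-2,6,11-trienoate, via alkenyllithium 15 (not isolated), via dialkenylzinc 16 (not isolated)
Conditions: t-BuLi (4.4 equiv), Et2O, −78 °C; ZnBr2 (1.1 equiv), −78 → 0 °C; TEEDA, (+)-MIB (10 mol%), hexanes/PhMe, then 10, 0 °C; aq. NH4Cl
Reagents that add atoms: none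
Why: Iodine–lithium exchange and transmetalation to zinc retain the olefin geometry, and the amino-alcohol-catalysed alkenylzinc addition (Noyori/Walsh type) delivers the alkenyl group to the Re face of the aldehyde, setting the 10S carbinol (C11 of the target) while the ester is untouched.

**Step 7**
Reactants: 17 the (10S)-allylic alcohol
Product: 18 methyl (2E,6E,10R,11Z)-13-[(tert-butyldimethylsilyl)oxy]-10-chloro-3,7,11-trimethyltrideca-2,6,11-trienoate
Conditions: PPh3, Cl3CC(O)CCl3, CH2Cl2, −20 → 0 °C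
Reagents that add atoms: hexachloroacetone, ClC(Cl)(Cl)C(=O)C(Cl)(Cl)Cl
Why: Magid chlorination turns allylic alcohols into chlorides by SN2 with inversion and without allylic transposition or loss of olefin geometry, giving the 10R chloride.

**Step 8**
Reactants: 18 the (10R)-allylic chloride
Product: 19 methyl (2E)-5-{(2S,3S)-3-[(3R,4Z)-6-[(tert-butyldimethylsilyl)oxy]-3-chloro-4-methylhex-4-en-1-yl]-3-methyloxiran-2-yl}-3-methylpent-2-enoate
Conditions: L-fructose-derived Shi ketone (ent-Shi catalyst, 30 mol%), Oxone (2KHSO5·KHSO4·K2SO4), K2CO3, Bu4NHSO4, Na2B4O7 buffer, MeCN/DMM/H2O, 0 °C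
Reagents that add atoms: potassium peroxymonosulfate (from Oxone), [K+].[O-]S(=O)(=O)OO
Why: Shi asymmetric epoxidation attacks only the electron-rich 6,7-olefin (the enoate and the olefin flanked by Cl and OSi are deactivated); the L-fructose-derived ketone gives the (S,S)-epoxide, the mirror image of the (R,R) sense of the D-fructose ketone on E-trisubstituted olefins.

**Step 9**
Reactants: 19 the (S,S)-epoxide
Product: 20 methyl (2E,6S,7R,10R,11Z)-13-[(tert-butyldimethylsilyl)oxy]-10-chloro-7-hydroperoxy-6-hydroxy-3,7,11-trimethyltrideca-2,11-dienoate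
Conditions: anhydrous H2O2 in Et2O (30 equiv), H3PMo12O40 (5 mol%), MgSO4, 20 °C
Reagents that add atoms: hydrogen peroxide, OO
Why: Molybdenum-catalysed perhydrolysis opens the trisubstituted epoxide at the tertiary carbon with inversion, which sets the 7R tertiary hydroperoxide (C8 of the target) and leaves the 6S alcohol (C7).

**Step 10**
Reactants: 20 the hydroxy hydroperoxide
Product: 21 methyl (2E,6S)-6-{(3R,6S)-6-[(2Z)-4-[(tert-butyldimethylsilyl)oxy]but-2-en-2-yl]-3-methyl-1,2-dioxan-3-yl}-6-hydroxy-3-methylhex-2-enoate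
Conditions: CsOH·H2O (1.1 equiv), DMF, 0 °C, 0.01 M
Reagents that add atoms: none
Why: The more acidic hydroperoxide is deprotonated in preference to the alcohol and closes the ring by 6-exo-tet SN2 on the allylic chloride with inversion (intramolecular hydroperoxide alkylation), giving the (3R,6S)-dioxane with the two chains cis.

**Step 11**
Reactants: 21 the dioxane ester
Product: 22 (2E,6S)-6-{(3R,6S)-6-[(2Z)-4-[(tert-butyldimethylsilyl)oxy]but-2-en-2-yl]-3-methyl-1,2-dioxan-3-yl}-3-methylhex-2-ene-1,6-diol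
Conditions: i-Bu2AlH (3.3 equiv), CH2Cl2, −78 °C; Rochelle salt
Reagents that add atoms: none
Why: Low-temperature DIBAL reduction takes the enoate to the allylic alcohol by 1,2-reduction and is tolerated by dialkyl peroxides and silyl ethers.

**Step 12**
Reactants: 22 the diol
Product: 23 (2E,6S)-6-{(3R,6S)-6-[(2Z)-4-[(tert-butyldimethylsilyl)oxy]but-2-en-2-yl]-3-methyl-1,2-dioxan-3-yl}-6-hydroxy-3-methylhex-2-enal
Conditions: MnO2 (20 equiv), CH2Cl2, 20 °C
Reagents that add atoms: none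
Why: Activated MnO2 oxidises only the allylic primary alcohol and keeps the E geometry.

**Step 13**
Reactants: 23 the hydroxy enal
Product: 24 (1S,4E)-1-{(3R,6S)-6-[(2Z)-4-[(tert-butyldimethylsilyl)oxy]but-2-en-2-yl]-3-methyl-1,2-dioxan-3-yl}-4-methyl-6-oxohex-4-en-1-yl acetate
Conditions: Ac2O, pyridine, DMAP (cat.), CH2Cl2, 0 → 20 °C
Reagents that add atoms: acetic anhydride, CC(=O)OC(C)=O
Why: DMAP-catalysed acylation installs the C7 acetate on the only free hydroxyl.

**Step 14**
Reactants: 24 the acetoxy enal; 25 vinylmagnesium bromide (4 equiv)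
Product: 27 (1S,4E,6S)-1-{(3R,6S)-6-[(2Z)-4-[(tert-butyldimethylsilyl)oxy]but-2-en-2-yl]-3-methyl-1,2-dioxan-3-yl}-6-hydroxy-4-methylocta-4,7-dien-1-yl acetate, via divinylzinc 26 (not isolated)
Conditions: 25, ZnCl2 (2 equiv), THF, 0 °C; 1,4-dioxane, filter; (−)-MIB (10 mol%), PhMe, then 24, −20 → 0 °C; aq. NH4Cl
Reagents that add atoms: none
Why: Amino-alcohol-catalysed divinylzinc addition (Oppolzer type) adds 1,2 to the Si face of the enal and sets the 6S carbinol (C2 of the target); acetate, silyl ether and dialkyl peroxide do not react with organozincs.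

**Step 15**
Reactants: 28 2-(bromomethyl)prop-2-enoic acid
Product: 29 2-[(phenylsulfonyl)methyl]prop-2-enoic acid
Conditions: PhSO2Na (2 equiv), MeOH, 65 °C; aq. HCl
Reagents that add atoms: sodium benzenesulfinate, [Na+].[O-]S(=O)c1ccccc1
Why: S-alkylation of the sulfinate by the allylic bromide gives the allyl sulfone that later serves as the radical leaving group.

**Step 16**
Reactants: 27 the (6S)-dienol; 29 2-[(phenylsulfonyl)methyl]prop-2-enoic acid
Product: 30 (3S,4E,8S)-8-acetoxy-8-{(3R,6S)-6-[(2Z)-4-[(tert-butyldimethylsilyl)oxy]but-2-en-2-yl]-3-methyl-1,2-dioxan-3-yl}-5-methylocta-1,4-dien-3-yl 2-[(phenylsulfonyl)methyl]prop-2-enoate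
Conditions: EDC·HCl, DMAP (10 mol%), CH2Cl2, 0 °C
Reagents that add atoms: none
Why: Steglich-type esterification acylates the carbinol oxygen, so the C2 configuration is retained.

**Step 17**
Reactants: 30 the diene ester
Product: 31 (1S,4E)-1-{(3R,6S)-6-[(2Z)-4-[(tert-butyldimethylsilyl)oxy]but-2-en-2-yl]-3-methyl-1,2-dioxan-3-yl}-4-methyl-5-{(2R)-5-oxo-4-[(phenylsulfonyl)methyl]-2,5-dihydrofuran-2-yl}pent-4-en-1-yl acetate
Conditions: second-generation Grubbs catalyst RuCl2(=CHPh)(H2IMes)(PCy3) (10 mol%), PhMe, 80 °C, 5 mM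
Reagents that add atoms: none
Why: Ring-closing metathesis between the terminal vinyl group and the 1,1-disubstituted acrylate closes the butenolide with loss of ethene; the trisubstituted olefins and the peroxide are spectators and the C2 center is untouched (descriptor becomes R by priority change only).

**Step 18**
Reactants: 31 the butenolide silyl ether
Product: 32 (1S,4E)-1-{(3R,6S)-6-[(2Z)-4-bromobut-2-en-2-yl]-3-methyl-1,2-dioxan-3-yl}-4-methyl-5-{(2R)-5-oxo-4-[(phenylsulfonyl)methyl]-2,5-dihydrofuran-2-yl}pent-4-en-1-yl acetate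
Conditions: Ph3PBr2 (1.5 equiv), CH2Cl2, 0 → 20 °C
Reagents that add atoms: dibromotriphenylphosphorane, BrP(Br)(c1ccccc1)(c1ccccc1)c1ccccc1
Why: Ph3PBr2 converts silyl ethers directly into bromides under neutral conditions (Palomo-type bromodesilyloxylation), which spares the base-sensitive butenolide and keeps the Z olefin.

**Step 19**
Reactants: 32 the allylic bromide
Product: 33 (1S,2R,3E,7S,8R,11S,12Z)-7-acetoxy-8,11-epidioxycembra-3,12,15(17)-trien-16,2-olide (target)
Conditions: (Bu3Sn)2 (1.2 equiv), hν (sunlamp, Pyrex), PhH, 2 mM, 15 °C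
Reagents that add atoms: none
Why: Proposed new method: Bu3Sn• from the photolysed distannane abstracts Br, the Z-allyl radical (configurationally stable at 15 °C on the time scale of ring closure) adds through its primary terminus C14 to the β-carbon C1 of the butenolide anti to the C2 side chain (trans ring fusion, 1S), the α-carbonyl radical then expels PhSO2• by β-scission to unveil the exocyclic methylene, and PhSO2• regenerates Bu3Sn• from the distannane; the closest known reactions are Pattenden's 14-membered allyl-radical macrocyclisations onto enones and intermolecular radical allyl transfer from 2-(sulfonylmethyl)acrylates under (Bu3Sn)2/hν.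

**Compound list**
1 | 2-(2-bromoethyl)-1,3-dioxolane | BrCCC1OCCO1 | starting material
2 | methyl but-2-ynoate | CC#CC(=O)OC | starting material
3 | [2-(1,3-dioxolan-2-yl)ethyl]magnesium bromide | Br[Mg]CCC1OCCO1 | intermediate (not isolated)
4 | methyl (2E)-5-(1,3-dioxolan-2-yl)-3-methylpent-2-enoate | COC(=O)/C=C(\C)CCC1OCCO1 | intermediate (not isolated)
5 | methyl (2E)-3-methyl-6-oxohex-2-enoate | COC(=O)/C=C(\C)CCC=O | intermediate
6 | isopropenylmagnesium bromide | CC(=C)[Mg]Br | starting material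
7 | methyl (2E)-6-hydroxy-3,7-dimethylocta-2,7-dienoate (racemic) | COC(=O)/C=C(\C)CCC(O)C(C)=C | intermediate
8 | ethyl vinyl ether | C=COCC | starting material
9 | methyl (2E)-6-(ethenyloxy)-3,7-dimethylocta-2,7-dienoate (racemic) | COC(=O)/C=C(\C)CCC(OC=C)C(C)=C | intermediate (not isolated)
10 | methyl (2E,6E)-3,7-dimethyl-10-oxodeca-2,6-dienoate | COC(=O)/C=C(\C)CC/C=C(\C)CCC=O | intermediate
11 | but-2-yn-1-ol | CC#CCO | starting material
12 | sodium cyclic alkenyl(alkoxy)bis(2-methoxyethoxy)aluminate (Al on C3, cis to CH2O) | [Na+].CC1=CCO[Al-]1(OCCOC)OCCOC | intermediate (not isolated)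
13 | (2Z)-3-iodobut-2-en-1-ol | C/C(I)=C/CO | intermediate
14 | tert-butyl{[(2Z)-3-iodobut-2-en-1-yl]oxy}dimethylsilane | C/C(I)=C/CO[Si](C)(C)C(C)(C)C | intermediate
15 | [(2E)-4-[(tert-butyldimethylsilyl)oxy]but-2-en-2-yl]lithium (Li cis to CH2OSi) | [Li]/C(C)=C\CO[Si](C)(C)C(C)(C)C | intermediate (not isolated)
16 | bis[(2Z)-4-[(tert-butyldimethylsilyl)oxy]but-2-en-2-yl]zinc | C/C(=C/CO[Si](C)(C)C(C)(C)C)[Zn]/C(C)=C\CO[Si](C)(C)C(C)(C)C | intermediate (not isolated)
17 | methyl (2E,6E,10S,11Z)-13-[(tert-butyldimethylsilyl)oxy]-10-hydroxy-3,7,11-trimethyltrideca-2,6,11-trienoate | COC(=O)/C=C(\C)CC/C=C(\C)CC[C@H](O)/C(C)=C\CO[Si](C)(C)C(C)(C)C | intermediate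
18 | methyl (2E,6E,10R,11Z)-13-[(tert-butyldimethylsilyl)oxy]-10-chloro-3,7,11-trimethyltrideca-2,6,11-trienoate | COC(=O)/C=C(\C)CC/C=C(\C)CC[C@@H](Cl)/C(C)=C\CO[Si](C)(C)C(C)(C)C | intermediate
19 | methyl (2E)-5-{(2S,3S)-3-[(3R,4Z)-6-[(tert-butyldimethylsilyl)oxy]-3-chloro-4-methylhex-4-en-1-yl]-3-methyloxiran-2-yl}-3-methylpent-2-enoate | COC(=O)/C=C(\C)CC[C@@H]1O[C@@]1(C)CC[C@@H](Cl)/C(C)=C\CO[Si](C)(C)C(C)(C)C | intermediate
20 | methyl (2E,6S,7R,10R,11Z)-13-[(tert-butyldimethylsilyl)oxy]-10-chloro-7-hydroperoxy-6-hydroxy-3,7,11-trimethyltrideca-2,11-dienoate | COC(=O)/C=C(\C)CC[C@H](O)[C@@](OO)(C)CC[C@@H](Cl)/C(C)=C\CO[Si](C)(C)C(C)(C)C | intermediate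
21 | methyl (2E,6S)-6-{(3R,6S)-6-[(2Z)-4-[(tert-butyldimethylsilyl)oxy]but-2-en-2-yl]-3-methyl-1,2-dioxan-3-yl}-6-hydroxy-3-methylhex-2-enoate | COC(=O)/C=C(\C)CC[C@H](O)[C@@]1(C)CC[C@H](OO1)/C(C)=C\CO[Si](C)(C)C(C)(C)C | intermediate
22 | (2E,6S)-6-{(3R,6S)-6-[(2Z)-4-[(tert-butyldimethylsilyl)oxy]but-2-en-2-yl]-3-methyl-1,2-dioxan-3-yl}-3-methylhex-2-ene-1,6-diol | OC/C=C(\C)CC[C@H](O)[C@@]1(C)CC[C@H](OO1)/C(C)=C\CO[Si](C)(C)C(C)(C)C | intermediate
23 | (2E,6S)-6-{(3R,6S)-6-[(2Z)-4-[(tert-butyldimethylsilyl)oxy]but-2-en-2-yl]-3-methyl-1,2-dioxan-3-yl}-6-hydroxy-3-methylhex-2-enal | O=C/C=C(\C)CC[C@H](O)[C@@]1(C)CC[C@H](OO1)/C(C)=C\CO[Si](C)(C)C(C)(C)C | intermediate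
24 | (1S,4E)-1-{(3R,6S)-6-[(2Z)-4-[(tert-butyldimethylsilyl)oxy]but-2-en-2-yl]-3-methyl-1,2-dioxan-3-yl}-4-methyl-6-oxohex-4-en-1-yl acetate | O=C/C=C(\C)CC[C@H](OC(C)=O)[C@@]1(C)CC[C@H](OO1)/C(C)=C\CO[Si](C)(C)C(C)(C)C | intermediate
25 | vinylmagnesium bromide | C=C[Mg]Br | starting material
26 | divinylzinc | C=C[Zn]C=C | intermediate (not isolated)
27 | (1S,4E,6S)-1-{(3R,6S)-6-[(2Z)-4-[(tert-butyldimethylsilyl)oxy]but-2-en-2-yl]-3-methyl-1,2-dioxan-3-yl}-6-hydroxy-4-methylocta-4,7-dien-1-yl acetate | C=C[C@H](O)/C=C(\C)CC[C@H](OC(C)=O)[C@@]1(C)CC[C@H](OO1)/C(C)=C\CO[Si](C)(C)C(C)(C)C | intermediate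
28 | 2-(bromomethyl)prop-2-enoic acid | C=C(CBr)C(=O)O | starting material
29 | 2-[(phenylsulfonyl)methyl]prop-2-enoic acid | C=C(CS(=O)(=O)c1ccccc1)C(=O)O | intermediate
30 | (3S,4E,8S)-8-acetoxy-8-{(3R,6S)-6-[(2Z)-4-[(tert-butyldimethylsilyl)oxy]but-2-en-2-yl]-3-methyl-1,2-dioxan-3-yl}-5-methylocta-1,4-dien-3-yl 2-[(phenylsulfonyl)methyl]prop-2-enoate | C=C[C@H](OC(=O)C(=C)CS(=O)(=O)c1ccccc1)/C=C(\C)CC[C@H](OC(C)=O)[C@@]1(C)CC[C@H](OO1)/C(C)=C\CO[Si](C)(C)C(C)(C)C | intermediate
31 | (1S,4E)-1-{(3R,6S)-6-[(2Z)-4-[(tert-butyldimethylsilyl)oxy]but-2-en-2-yl]-3-methyl-1,2-dioxan-3-yl}-4-methyl-5-{(2R)-5-oxo-4-[(phenylsulfonyl)methyl]-2,5-dihydrofuran-2-yl}pent-4-en-1-yl acetate | O=C1O[C@@H](C=C1CS(=O)(=O)c1ccccc1)/C=C(\C)CC[C@H](OC(C)=O)[C@@]2(C)CC[C@H](OO2)/C(C)=C\CO[Si](C)(C)C(C)(C)C | intermediate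
32 | (1S,4E)-1-{(3R,6S)-6-[(2Z)-4-bromobut-2-en-2-yl]-3-methyl-1,2-dioxan-3-yl}-4-methyl-5-{(2R)-5-oxo-4-[(phenylsulfonyl)methyl]-2,5-dihydrofuran-2-yl}pent-4-en-1-yl acetate | O=C1O[C@@H](C=C1CS(=O)(=O)c1ccccc1)/C=C(\C)CC[C@H](OC(C)=O)[C@@]2(C)CC[C@H](OO2)/C(C)=C\CBr | intermediate
33 | (1S,2R,3E,7S,8R,11S,12Z)-7-acetoxy-8,11-epidioxycembra-3,12,15(17)-trien-16,2-olide | C=C1C(=O)O[C@@H]2/C=C(\C)CC[C@H](OC(C)=O)[C@@]3(C)CC[C@H](OO3)/C(C)=C\C[C@@H]12 | target

**Step count**
Total: 19 steps. Longest linear sequence: 16 steps (1, 2, 3, 6–14, 16–19). The three ligand- or catalyst-controlled steps (6, 8, 14) are independent, so minor diastereomers are removed by chromatography at 21 and 27.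

**Steps most likely to fail, with fallbacks**

Step 19 (radical ring closure). The allyl radical may add too slowly to the substituted butenolide, may lose its Z geometry, or may fragment the neighbouring peroxide. The fallback sets out from 27 and returns at 33, and separates ring closure from methylene installation. Alcohol 27 is esterified with acrylic acid (DCC, DMAP) to the acrylate ester F1. Ring-closing metathesis with the second-generation Grubbs catalyst gives the unsubstituted butenolide F2, and Ph3PBr2 gives the allylic bromide F3. A Pattenden-type reductive allyl-radical macrocyclisation (Bu3SnH by syringe pump, Et3B/air, PhH, 20 °C, 2 mM) closes the ring anti to the C2 chain to the saturated lactone F4. LiN(SiMe3)2 at −78 °C followed by Eschenmoser's salt gives the Mannich base F5, and MeI then NaHCO3 eliminates trimethylamine to give 33.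

Step 10 (peroxide ring closure, together with step 9). The β-hydroxy hydroperoxide may fragment under base, or the silyl ether may not survive the acidic perhydrolysis. The fallback sets out from 19 and returns at 21, and reverses the order of the two C–O bond formations. The allylic chloride of 19 is displaced with 2-methoxyprop-2-yl hydroperoxide and CsOH in DMF (SN2, inversion) to the epoxy peroxyketal F6. Catalytic camphorsulfonic acid in CH2Cl2/MeOH then frees the secondary hydroperoxide F7, which is not isolated and opens the epoxide at the tertiary carbon (6-exo, inversion) to give 21 directly.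

Step 6 (ligand-controlled alkenylzinc addition). The enantioselectivity with this hindered Z-alkenylzinc may be low. The fallback sets out from 10 and 14 and returns at 17, and sets the center by reduction instead of addition. Alkenyllithium 15 (from 14, t-BuLi) is added to 10 at −78 °C to give the racemic allylic alcohol F8. Dess–Martin periodinane gives the Z-enone F9, and (R)-Me-CBS/catecholborane at −78 °C reduces it to the (10S)-alcohol 17.

**Further compounds**
F1 | step 19 | (3S,4E,8S)-8-acetoxy-8-{(3R,6S)-6-[(2Z)-4-[(tert-butyldimethylsilyl)oxy]but-2-en-2-yl]-3-methyl-1,2-dioxan-3-yl}-5-methylocta-1,4-dien-3-yl prop-2-enoate | C=C[C@H](OC(=O)C=C)/C=C(\C)CC[C@H](OC(C)=O)[C@@]1(C)CC[C@H](OO1)/C(C)=C\CO[Si](C)(C)C(C)(C)C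
F2 | step 19 | (1S,4E)-1-{(3R,6S)-6-[(2Z)-4-[(tert-butyldimethylsilyl)oxy]but-2-en-2-yl]-3-methyl-1,2-dioxan-3-yl}-4-methyl-5-[(2S)-5-oxo-2,5-dihydrofuran-2-yl]pent-4-en-1-yl acetate | O=C1O[C@@H](C=C1)/C=C(\C)CC[C@H](OC(C)=O)[C@@]2(C)CC[C@H](OO2)/C(C)=C\CO[Si](C)(C)C(C)(C)C
F3 | step 19 | (1S,4E)-1-{(3R,6S)-6-[(2Z)-4-bromobut-2-en-2-yl]-3-methyl-1,2-dioxan-3-yl}-4-methyl-5-[(2S)-5-oxo-2,5-dihydrofuran-2-yl]pent-4-en-1-yl acetate | O=C1O[C@@H](C=C1)/C=C(\C)CC[C@H](OC(C)=O)[C@@]2(C)CC[C@H](OO2)/C(C)=C\CBr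
F4 | step 19 | (1S,2S,3E,7S,8R,11S,12Z)-7-acetoxy-8,11-epidioxy-17-norcembra-3,12-dien-16,2-olide | C1C(=O)O[C@@H]2/C=C(\C)CC[C@H](OC(C)=O)[C@@]3(C)CC[C@H](OO3)/C(C)=C\C[C@@H]12
F5 | step 19 | 17-(dimethylamino)-15,17-dihydro derivative of 33 (mixture at C15) | CN(C)CC1C(=O)O[C@@H]2/C=C(\C)CC[C@H](OC(C)=O)[C@@]3(C)CC[C@H](OO3)/C(C)=C\C[C@@H]12
F6 | step 10 | methyl (2E)-5-{(2S,3S)-3-[(3S,4Z)-6-[(tert-butyldimethylsilyl)oxy]-3-[(2-methoxypropan-2-yl)peroxy]-4-methylhex-4-en-1-yl]-3-methyloxiran-2-yl}-3-methylpent-2-enoate | COC(=O)/C=C(\C)CC[C@@H]1O[C@@]1(C)CC[C@H](OOC(C)(C)OC)/C(C)=C\CO[Si](C)(C)C(C)(C)C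
F7 | step 10 | methyl (2E)-5-{(2S,3S)-3-[(3S,4Z)-6-[(tert-butyldimethylsilyl)oxy]-3-hydroperoxy-4-methylhex-4-en-1-yl]-3-methyloxiran-2-yl}-3-methylpent-2-enoate | COC(=O)/C=C(\C)CC[C@@H]1O[C@@]1(C)CC[C@H](OO)/C(C)=C\CO[Si](C)(C)C(C)(C)C
F8 | step 6 | methyl (2E,6E,11Z)-13-[(tert-butyldimethylsilyl)oxy]-10-hydroxy-3,7,11-trimethyltrideca-2,6,11-trienoate (racemic) | COC(=O)/C=C(\C)CC/C=C(\C)CCC(O)/C(C)=C\CO[Si](C)(C)C(C)(C)C
F9 | step 6 | methyl (2E,6E,11Z)-13-[(tert-butyldimethylsilyl)oxy]-3,7,11-trimethyl-10-oxotrideca-2,6,11-trienoate | COC(=O)/C=C(\C)CC/C=C(\C)CCC(=O)/C(C)=C\CO[Si](C)(C)C(C)(C)C
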